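**Remark (assumption):** 8-methoxynaphthalen-1-ol (1) is taken as a catalogue compound. The two biaryl axes of the target each carry only one ortho oxygen and one peri C–H, so they are treated as freely rotating, in line with the target SMILES, which has no stereo descriptors.

**Numbering used throughout** (full list after the steps): 1 8-methoxynaphthalen-1-ol; 2 its 2-carbaldehyde; 3 MOM ether of 2; 4 (E)-iodoalkene from 3; 5 4-bromo derivative of 1; 6 MOM ether of 5; 7 arylacetate from 6; 8 diaryl butenoate from 7 and 4; 9 3-bromoanisole; 10 lithium dienolate of 8; 11 3-methoxybenzyne; 12 4H-naphthalen-1-one; 13 bis-MOM trimer; 14 target.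

## Analysis of the target

Target 14 (C33H26O6) is a linear trimer of 8-methoxynaphthalen-1-ol. The units are called A, B and C; in each, ring 1 is the phenol ring (C1, C2, C3, C4, C4a, C8a) and ring 2 the methoxy ring (C4a, C5, C6, C7, C8, C8a). Unit A is bonded through its C2 (ortho to its OH) to C4 of the central unit B, and unit B is bonded through its C2 to C4 of unit C (para to the OH of C). Ring B1 is therefore 1,2,4-trisubstituted (OH, aryl, aryl), with only C3 left as CH. There is no stereocentre. The sensitive groups are three electron-rich naphthols, each hydrogen-bonded to a peri methoxy group; they are easily oxidised to quinones or coupled further, and at the end they must be told apart from three aryl methyl ethers. The difficulty is one of position: three almost identical units must be joined ortho-to-para twice, yet C2 and C4 of the free naphthol are both nucleophilic, and in a dialkoxy derivative the two rings are equally activated. The feature that decides the strategy lies in unit B: the fusion carbons C4a and C8a are neighbours, C8a carries the carbinol carbon C1 and sits next to C8–OMe, and C4a carries C4, the carbon bonded to unit A. Ring B2 is thus the footprint of 3-methoxybenzyne (triple bond C4a≡C8a) that has taken up an acyl carbon next to OMe and a carbon nucleophile at the remote carbon, and C1–C2–C3–C4 of ring B1 is a four-carbon ester chain whose α carbon bears unit C and whose γ carbon bears unit A.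

## Retrosynthetic reasoning

**14 to 13.** The two outer hydroxyl groups are masked as methoxymethyl ethers in 13, while the OH of unit B is free because it is created by the ring-forming step. An acetal is chosen because it survives lithium amides, organozinc and organochromium reagents and is removed by acid that leaves aryl methyl ethers alone.

**13 to 8 and 11 (from 9).** Ring B1 is cut at C4–C4a and C1–C8a, the two bonds that tie it to ring B2, and C1 is taken back to an ester carbon. This leaves 3-methoxybenzyne 11 and the dienolate 10 of butenoate 8, which already carries unit C on C2 and unit A on C4. The cut is made here because the central unit then never has to be functionalised selectively at C2 and C4: the 1,2,4-pattern is written into the chain, and the peri OH/OMe relation is set by the polarisation of 11. The forward reaction must bond C4 of 10 to the aryne carbon remote from OMe and the ester carbon to the aryne carbon next to OMe, expel ethoxide to give dienone 12, and let 12 tautomerise to the naphthol.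

**8 to 7 and 4.** The C2–C3 bond (sp3–sp2) is cut to the arylacetate 7 as enolate partner and the (E)-iodoalkene 4 as electrophile. This bond is chosen because its formation has no regiochemical ambiguity, and because the alkene geometry, which the key step needs to be E, is fixed beforehand in 4.

**7 to 6 to 5 to 1.** The acetate side chain of 7 comes from aryl bromide 6 by coupling with a zinc ester enolate. Bromide 6 comes from bromonaphthol 5, and 5 from para-bromination of 1. Bromination must come before protection: only in the free naphthol is ring 1 clearly more activated than ring 2.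

**4 to 3 to 2 to 1.** The iodoalkene 4 comes from aldehyde 3 by one-carbon halo-olefination, 3 from hydroxy aldehyde 2 by protection, and 2 from 1 by magnesium-mediated formylation, which can only occur ortho to OH. Both outer units thus diverge from 1 through its two innate selectivities: ortho through the metal chelate, para through electrophilic substitution.

## Alternatives that were turned down

**Alternative 1:** the textbook route. Both biaryl bonds are disconnected by Suzuki–Miyaura coupling. The forward key step is two successive chemoselective couplings on 4-bromo-2-iodo-8-methoxy-1-(methoxymethoxy)naphthalene A1: first at C–I with the unit C boronate 2-[5-methoxy-4-(methoxymethoxy)naphthalen-1-yl]-4,4,5,5-tetramethyl-1,3,2-dioxaborolane A2, then at C–Br with the corresponding 2-boron derivative of unit A. It was turned down for three reasons. It needs three differently functionalised versions of the same naphthol and a regiodefined dihalogenation of the central unit. Both couplings form hindered biaryls from ortho-alkoxy boron reagents that are prone to protodeboronation. And the step count is about the same as the chosen route, with no step that builds a ring. A variant of it is kept as the fallback for the key step.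

**Alternative 2:** the biomimetic route. Both biaryl bonds are disconnected to 1 itself; the forward key step is a one-electron oxidative phenol coupling of 1 (FeCl3, Ag2O or an oxidase with O2). The first coupling would have to give the ortho–para dimer 2-(4-hydroxy-5-methoxynaphthalen-1-yl)-8-methoxynaphthalen-1-ol A3, and A3 would have to couple once more through C2 of its para-linked unit with C4 of a third molecule of 1. It was turned down because the naphthoxyl radical has spin density at both C2 and C4, so the para–para dimer 4-(4-hydroxy-5-methoxynaphthalen-1-yl)-8-methoxynaphthalen-1-ol A4 and the ortho–ortho dimer compete. A3 is also more easily oxidised than 1, and nothing in the substrate directs the second coupling. It would be one step, but its selectivity cannot be defended.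

**Alternative 3:** the same aryne with a furan. Ring B1 is disconnected at the same two bonds, but the four-carbon partner is 2-[8-methoxy-1-(methoxymethoxy)naphthalen-2-yl]-4-[5-methoxy-4-(methoxymethoxy)naphthalen-1-yl]furan A5. A [4+2] cycloaddition with 11 would give the oxabicycle 5-methoxy-3-[5-methoxy-4-(methoxymethoxy)naphthalen-1-yl]-1-[8-methoxy-1-(methoxymethoxy)naphthalen-2-yl]-1,4-dihydro-1,4-epoxynaphthalene A6, and acid would open it to the naphthol by cleaving the C–O bond at the aryl-bearing bridgehead. The ring opening is well directed, but the cycloaddition is not. The required adduct A6 needs the unsubstituted, more nucleophilic furan terminus to bond to the aryne carbon next to OMe, whereas the polarisation of 11 favours the opposite pairing and only sterics argue for A6. A5 would also need two cross-couplings on a furan. In the chosen route the ester carbon of the dienolate cannot act as the nucleophilic terminus, so this ambiguity does not arise.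

Key step: step 8

## Route

Step 1
Reactants: 1 8-methoxynaphthalen-1-ol
Product: 2 1-hydroxy-8-methoxynaphthalene-2-carbaldehyde
Conditions: MgCl2, Et3N, (CH2O)n, MeCN, reflux; aq HCl
Reagents that add atoms: formaldehyde (from paraformaldehyde), C=O
Why: Magnesium-mediated ortho-formylation (Casnati–Skattebøl): the magnesium naphtholate delivers formaldehyde through an O–Mg–O=CH2 chelate to the only ortho position, C2, and a second formaldehyde oxidises the hydroxymethyl intermediate by hydride transfer. C4 is not reached by this chelate-bound electrophile.

Step 2
Reactants: 2 1-hydroxy-8-methoxynaphthalene-2-carbaldehyde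
Product: 3 8-methoxy-1-(methoxymethoxy)naphthalene-2-carbaldehyde
Conditions: MOMCl, i-Pr2NEt, CH2Cl2, 0 to 40 °C
Reagents that add atoms: chloromethyl methyl ether, COCCl
Why: O-alkylation of the naphthol with a reactive α-chloro ether; the MOM ether should survive the organochromium, palladium enolate and lithium amide steps and is cleaved at the end by acid that leaves the methyl ethers.

Step 3
Reactants: 3 8-methoxy-1-(methoxymethoxy)naphthalene-2-carbaldehyde
Product: 4 2-[(E)-2-iodoethenyl]-8-methoxy-1-(methoxymethoxy)naphthalene
Conditions: CHI3, CrCl2, THF, 0 °C to rt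
Reagents that add atoms: iodoform, IC(I)I
Why: Takai olefination: the geminal dichromium species formed from iodoform and divalent chromium adds to the aldehyde and eliminates to the (E)-iodoalkene, as is usual for aryl aldehydes. The E geometry is what later lets the diene reach its s-cis form.

Step 4
Reactants: 1 8-methoxynaphthalen-1-ol
Product: 5 4-bromo-8-methoxynaphthalen-1-ol
Conditions: NBS (1.0 equiv), MeCN, −20 to 0 °C, dark
Reagents that add atoms: N-bromosuccinimide, O=C1CCC(=O)N1Br
Why: Electrophilic aromatic bromination: the free OH is the strongest donor, so ring 1 should react before the methoxy ring, and in polar MeCN without an amine C4 (para) is preferred over C2, the more so as the OH is held in the peri hydrogen bond to OMe and cannot steer the reagent to C2. The step precedes protection because a 1,8-dialkoxynaphthalene has two equally activated rings.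

Step 5
Reactants: 5 4-bromo-8-methoxynaphthalen-1-ol
Product: 6 1-bromo-5-methoxy-4-(methoxymethoxy)naphthalene
Conditions: MOMCl, i-Pr2NEt, CH2Cl2, 0 °C to rt
Reagents that add atoms: chloromethyl methyl ether, COCCl
Why: Same O-alkylation as in step 2; the acetal removes the acidic OH before the organozinc coupling and the strong-base steps.

Step 6
Reactants: 6 1-bromo-5-methoxy-4-(methoxymethoxy)naphthalene
Product: 7 ethyl 2-[5-methoxy-4-(methoxymethoxy)naphthalen-1-yl]acetate
Conditions: BrZnCH2CO2Et (from ethyl bromoacetate, Zn dust, THF), Pd2(dba)3 (2 mol %), XPhos (8 mol %), THF, 65 °C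
Reagents that add atoms: ethyl bromoacetate, BrCC(=O)OCC (used as its zinc reagent BrZnCH2CO2Et)
Why: Negishi-type coupling of a Reformatsky reagent with an aryl bromide; the neutral zinc enolate tolerates the ester and the acetal and should give the mono-arylated acetate, because the product is not deprotonated under these conditions.

Step 7
Reactants: 7 ethyl 2-[5-methoxy-4-(methoxymethoxy)naphthalen-1-yl]acetate; 4 2-[(E)-2-iodoethenyl]-8-methoxy-1-(methoxymethoxy)naphthalene
Product: 8 ethyl (3E)-2-[5-methoxy-4-(methoxymethoxy)naphthalen-1-yl]-4-[8-methoxy-1-(methoxymethoxy)naphthalen-2-yl]but-3-enoate (racemic at C2)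
Conditions: LiN(SiMe3)2 (2.2 equiv), Pd2(dba)3 (2.5 mol %), P(t-Bu)3·HBF4 (10 mol %), toluene, rt to 50 °C; AcOH quench
Reagents that add atoms: none
Why: Palladium-catalysed α-alkenylation of an ester enolate: oxidative addition of zerovalent palladium into the C–I bond with retention of the E geometry, transmetalation with the lithium enolate of 7 and reductive elimination form C2–C3. The second equivalent of base deprotonates the more acidic product, which should prevent a second coupling; C2 is formed racemic and is made planar again in step 8, and any shift of the double bond into conjugation is harmless because both isomers give the same dienolate.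

Step 8
Reactants: 8 ethyl (3E)-2-[5-methoxy-4-(methoxymethoxy)naphthalen-1-yl]-4-[8-methoxy-1-(methoxymethoxy)naphthalen-2-yl]but-3-enoate; 9 1-bromo-3-methoxybenzene (3-bromoanisole)
Product: 13 8-methoxy-2-[5-methoxy-4-(methoxymethoxy)naphthalen-1-yl]-4-[8-methoxy-1-(methoxymethoxy)naphthalen-2-yl]naphthalen-1-ol, via lithium dienolate 10 (not isolated), via 3-methoxybenzyne 11 (not isolated), via 4H-naphthalen-1-one 12 (not isolated)
Conditions: lithium 2,2,6,6-tetramethylpiperidide (from the amine and n-BuLi, 4 equiv), THF, −78 °C; then 9 (2 equiv), −78 to 0 °C; AcOH quench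
Reagents that add atoms: none
Why: The amide base deprotonates 8 at C2 to the dienolate 10, an electron-rich 1,1-dioxy diene, and deprotonates 9 between Br and OMe, after which loss of LiBr gives the aryne 11. The nucleophilic terminus C4 of 10 should add to the aryne carbon meta to OMe, which the C–O dipole makes the more electrophilic end and which leaves the developing aryl anion on the carbon next to OMe, where the inductive effect stabilises it; that carbon then bonds to the ester carbon C1 (a formal [4+2] annulation, at its stepwise limit an addition followed by 6-exo-trig acyl substitution). Loss of lithium ethoxide gives dienone 12, whose doubly benzylic C4–H is removed by base so that ring B1 aromatises to the naphtholate of 13; the oxidation level is right without oxidant or reductant. The closest known reaction type is the annulation of arynes, generated from haloanisoles with lithium amides, with lithium dienolates of unsaturated esters to give 1-naphthols, in which 3-methoxybenzyne gives 8-methoxy-1-naphthols. Ring B1 is closed by two new bonds, C4–C4a and C1–C8a, and no stereocentre is set, since the transient C4 centre of 12 is lost on aromatisation. Three selectivities are needed: the aryne regiochemistry, secured by the OMe beside the triple bond; γ- over α-bonding of 10, favoured by the 1-naphthyl group that shields C2 and by the fact that only γ-bonding can be followed by six-membered ring closure; and the s-cis diene, accessible because C3=C4 is E, so unit A points outwards. The hindered amide is chosen because it adds to arynes only slowly, and the product naphtholate is blocked at C2 and C4 and flanked at oxygen, so it should not consume aryne.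

Step 9
Reactants: 13 8-methoxy-2-[5-methoxy-4-(methoxymethoxy)naphthalen-1-yl]-4-[8-methoxy-1-(methoxymethoxy)naphthalen-2-yl]naphthalen-1-ol
Product: 14 2-(4-hydroxy-5-methoxynaphthalen-1-yl)-4-(1-hydroxy-8-methoxynaphthalen-2-yl)-8-methoxynaphthalen-1-ol
Conditions: 3 M aq HCl, MeOH/THF, 50 °C, under argon
Reagents that add atoms: none
Why: Acid-catalysed acetal cleavage: methanol traps the methoxymethyl cation as dimethoxymethane and the aryl methyl ethers are inert under these conditions. Argon is used because the trinaphthol is expected to be sensitive to oxidation.

## Compound list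

1 | 8-methoxynaphthalen-1-ol | COc1cccc2cccc(O)c12 | starting material
2 | 1-hydroxy-8-methoxynaphthalene-2-carbaldehyde | COc1cccc2ccc(C=O)c(O)c12 | intermediate
3 | 8-methoxy-1-(methoxymethoxy)naphthalene-2-carbaldehyde | COCOc1c(C=O)ccc2cccc(OC)c12 | intermediate
4 | 2-[(E)-2-iodoethenyl]-8-methoxy-1-(methoxymethoxy)naphthalene | COCOc1c(/C=C/I)ccc2cccc(OC)c12 | intermediate
5 | 4-bromo-8-methoxynaphthalen-1-ol | COc1cccc2c(Br)ccc(O)c12 | intermediate
6 | 1-bromo-5-methoxy-4-(methoxymethoxy)naphthalene | COCOc1ccc(Br)c2cccc(OC)c12 | intermediate
7 | ethyl 2-[5-methoxy-4-(methoxymethoxy)naphthalen-1-yl]acetate | CCOC(=O)Cc1ccc(OCOC)c2c(OC)cccc12 | intermediate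
8 | ethyl (3E)-2-[5-methoxy-4-(methoxymethoxy)naphthalen-1-yl]-4-[8-methoxy-1-(methoxymethoxy)naphthalen-2-yl]but-3-enoate (racemic) | CCOC(=O)C(/C=C/c1ccc2cccc(OC)c2c1OCOC)c1ccc(OCOC)c2c(OC)cccc12 | intermediate
9 | 1-bromo-3-methoxybenzene (3-bromoanisole) | COc1cccc(Br)c1 | starting material
10 | lithium dienolate of 8 (lithium 1-ethoxy-2,4-diarylbuta-1,3-dien-1-olate, 3E) | [Li+].CCOC([O-])=C(/C=C/c1ccc2cccc(OC)c2c1OCOC)c1ccc(OCOC)c2c(OC)cccc12 | intermediate
11 | 3-methoxybenzyne (1-methoxy-2,3-didehydrobenzene) | COC1=CC=CC#C1 | intermediate
12 | 8-methoxy-2-[5-methoxy-4-(methoxymethoxy)naphthalen-1-yl]-4-[8-methoxy-1-(methoxymethoxy)naphthalen-2-yl]naphthalen-1(4H)-one (racemic) | COc1cccc2c1C(=O)C(c1ccc(OCOC)c3c(OC)cccc13)=CC2c1ccc2cccc(OC)c2c1OCOC | intermediate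
13 | 8-methoxy-2-[5-methoxy-4-(methoxymethoxy)naphthalen-1-yl]-4-[8-methoxy-1-(methoxymethoxy)naphthalen-2-yl]naphthalen-1-ol | COc1cccc2ccc(-c3cc(-c4ccc(OCOC)c5c(OC)cccc45)c(O)c4c(OC)cccc34)c(OCOC)c12 | intermediate
14 | 2-(4-hydroxy-5-methoxynaphthalen-1-yl)-4-(1-hydroxy-8-methoxynaphthalen-2-yl)-8-methoxynaphthalen-1-ol | COc1cccc2ccc(-c3cc(-c4ccc(O)c5c(OC)cccc45)c(O)c4c(OC)cccc34)c(O)c12 | target

## Step count and risk

Total step count: 9. Longest linear sequence: 6 steps (steps 1, 2, 3, 7, 8, 9 or steps 4, 5, 6, 7, 8, 9).

**Step 8 (key step).** The most likely failure is bonding of the dienolate through its α carbon instead of its γ carbon, which leads to a quaternary α-aryl ester that cannot close ring B1. Consumption of the aryne by the amide base or by ethoxide, and a low population of the s-cis dienolate (both termini carry bulky naphthyl groups), would also lower conversion. The fallback abandons ring construction and joins the three units by cross-coupling; it sets out from 1 and 6 and comes back to the route at 14. Compound 1 is protected (MOMCl, i-Pr2NEt) as 1-methoxy-8-(methoxymethoxy)naphthalene F1. Directed ortho-lithiation next to the acetal (n-BuLi, TMEDA, Et2O, 0 °C), then B(OMe)3 and aqueous work-up, gives [8-methoxy-1-(methoxymethoxy)naphthalen-2-yl]boronic acid F2. Suzuki–Miyaura coupling of F2 with 6 (Pd(OAc)2, SPhos, K3PO4, toluene/water, 90 °C) gives 8-methoxy-2-[5-methoxy-4-(methoxymethoxy)naphthalen-1-yl]-1-(methoxymethoxy)naphthalene F3, in which the unit derived from 6 is now unit B. A second ortho-lithiation, possible only next to the acetal of unit B, followed by borylation gives {8-methoxy-4-[8-methoxy-1-(methoxymethoxy)naphthalen-2-yl]-1-(methoxymethoxy)naphthalen-2-yl}boronic acid F4. A second coupling with 6 under the same conditions gives 8-methoxy-4-[8-methoxy-1-(methoxymethoxy)naphthalen-2-yl]-2-[5-methoxy-4-(methoxymethoxy)naphthalen-1-yl]-1-(methoxymethoxy)naphthalene F5, and the conditions of step 9 then remove all three acetals to give 14.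

**Step 7.** Base-induced loss of HI from the iodoalkene (to the arylalkyne) may outrun oxidative addition, and reductive elimination from the hindered palladium enolate may be slow, so that the halide is merely reduced. The fallback forms the same carbon chain by aldol chemistry; it sets out from 3 and 7 and comes back at dienolate 10 in step 8. Wittig reaction of 3 with Ph3P=CHOMe gives 8-methoxy-2-(2-methoxyethenyl)-1-(methoxymethoxy)naphthalene F6 (E/Z mixture). Brief mild hydrolysis of the enol ether (dilute acid in THF at 0 °C, conditions under which the aryl acetal should persist) gives 2-[8-methoxy-1-(methoxymethoxy)naphthalen-2-yl]acetaldehyde F7. Addition of the lithium enolate of 7 (LiN(i-Pr)2, THF, −78 °C) to F7 gives ethyl 3-hydroxy-2-[5-methoxy-4-(methoxymethoxy)naphthalen-1-yl]-4-[8-methoxy-1-(methoxymethoxy)naphthalen-2-yl]butanoate F8 (diastereomer mixture). Dehydration with the Burgess reagent gives ethyl 2-[5-methoxy-4-(methoxymethoxy)naphthalen-1-yl]-4-[8-methoxy-1-(methoxymethoxy)naphthalen-2-yl]but-2-enoate F9, whose γ-deprotonation under the conditions of step 8 gives 10. The drawback is that the geometry of C3=C4 is then set only in the deprotonation.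

**Step 4.** Bromination may partly go to C2, run on to the 2,4-dibromide, or touch the methoxy ring at C5, which would cost material and require a difficult separation. The fallback over-brominates on purpose and then removes one bromine; it sets out from 1 and comes back at 6. Two equivalents of NBS give 2,4-dibromo-8-methoxynaphthalen-1-ol F10, and protection (MOMCl, i-Pr2NEt) gives 2,4-dibromo-8-methoxy-1-(methoxymethoxy)naphthalene F11. One equivalent of n-BuLi at −78 °C should exchange the bromine at C2, which is activated and chelated by the neighbouring acetal, and a methanol quench then gives 6.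

**Step 3.** The E selectivity of the halo-olefination may be incomplete, and divalent chromium may reduce the aldehyde to the pinacol dimer. The fallback sets the geometry by a syn addition; it sets out from 3 and comes back at 4. Ohira–Bestmann homologation (dimethyl (1-diazo-2-oxopropyl)phosphonate, K2CO3, MeOH) gives 2-ethynyl-8-methoxy-1-(methoxymethoxy)naphthalene F12. Hydrozirconation with Cp2Zr(H)Cl followed by iodine then gives 4 as the E isomer only.

## Further compounds

F1 | step 8 | 1-methoxy-8-(methoxymethoxy)naphthalene | COCOc1cccc2cccc(OC)c12
F2 | step 8 | [8-methoxy-1-(methoxymethoxy)naphthalen-2-yl]boronic acid | COCOc1c(B(O)O)ccc2cccc(OC)c12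
F3 | step 8 | 8-methoxy-2-[5-methoxy-4-(methoxymethoxy)naphthalen-1-yl]-1-(methoxymethoxy)naphthalene | COCOc1c(-c2ccc(OCOC)c3c(OC)cccc23)ccc2cccc(OC)c12
F4 | step 8 | {8-methoxy-4-[8-methoxy-1-(methoxymethoxy)naphthalen-2-yl]-1-(methoxymethoxy)naphthalen-2-yl}boronic acid | COCOc1c(-c2cc(B(O)O)c(OCOC)c3c(OC)cccc23)ccc2cccc(OC)c12
F5 | step 8 | 8-methoxy-4-[8-methoxy-1-(methoxymethoxy)naphthalen-2-yl]-2-[5-methoxy-4-(methoxymethoxy)naphthalen-1-yl]-1-(methoxymethoxy)naphthalene | COc1cccc2ccc(-c3cc(-c4ccc(OCOC)c5c(OC)cccc45)c(OCOC)c4c(OC)cccc34)c(OCOC)c12
F6 | step 7 | 8-methoxy-2-(2-methoxyethenyl)-1-(methoxymethoxy)naphthalene (E/Z mixture) | COC=Cc1ccc2cccc(OC)c2c1OCOC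
F7 | step 7 | 2-[8-methoxy-1-(methoxymethoxy)naphthalen-2-yl]acetaldehyde | O=CCc1ccc2cccc(OC)c2c1OCOC
F8 | step 7 | ethyl 3-hydroxy-2-[5-methoxy-4-(methoxymethoxy)naphthalen-1-yl]-4-[8-methoxy-1-(methoxymethoxy)naphthalen-2-yl]butanoate (diastereomer mixture) | CCOC(=O)C(C(O)Cc1ccc2cccc(OC)c2c1OCOC)c1ccc(OCOC)c2c(OC)cccc12
F9 | step 7 | ethyl 2-[5-methoxy-4-(methoxymethoxy)naphthalen-1-yl]-4-[8-methoxy-1-(methoxymethoxy)naphthalen-2-yl]but-2-enoate (E/Z mixture) | CCOC(=O)C(=CCc1ccc2cccc(OC)c2c1OCOC)c1ccc(OCOC)c2c(OC)cccc12
F10 | step 4 | 2,4-dibromo-8-methoxynaphthalen-1-ol | COc1cccc2c(Br)cc(Br)c(O)c12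
F11 | step 4 | 2,4-dibromo-8-methoxy-1-(methoxymethoxy)naphthalene | COCOc1c(Br)cc(Br)c2cccc(OC)c12
F12 | step 3 | 2-ethynyl-8-methoxy-1-(methoxymethoxy)naphthalene | C#Cc1ccc2cccc(OC)c2c1OCOC
A1 | alternative 1 | 4-bromo-2-iodo-8-methoxy-1-(methoxymethoxy)naphthalene | COCOc1c(I)cc(Br)c2cccc(OC)c12
A2 | alternative 1 | 2-[5-methoxy-4-(methoxymethoxy)naphthalen-1-yl]-4,4,5,5-tetramethyl-1,3,2-dioxaborolane | COCOc1ccc(B2OC(C)(C)C(C)(C)O2)c2cccc(OC)c12
A3 | alternative 2 | 2-(4-hydroxy-5-methoxynaphthalen-1-yl)-8-methoxynaphthalen-1-ol | COc1cccc2ccc(-c3ccc(O)c4c(OC)cccc34)c(O)c12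
A4 | alternative 2 | 4-(4-hydroxy-5-methoxynaphthalen-1-yl)-8-methoxynaphthalen-1-ol | COc1cccc2c(-c3ccc(O)c4c(OC)cccc34)ccc(O)c12
A5 | alternative 3 | 2-[8-methoxy-1-(methoxymethoxy)naphthalen-2-yl]-4-[5-methoxy-4-(methoxymethoxy)naphthalen-1-yl]furan | COCOc1c(-c2cc(-c3ccc(OCOC)c4c(OC)cccc34)co2)ccc2cccc(OC)c12
A6 | alternative 3 | 5-methoxy-3-[5-methoxy-4-(methoxymethoxy)naphthalen-1-yl]-1-[8-methoxy-1-(methoxymethoxy)naphthalen-2-yl]-1,4-dihydro-1,4-epoxynaphthalene (racemic) | COc1cccc2c1C1OC2(c3ccc4cccc(OC)c4c3OCOC)C=C1c1ccc(OCOC)c2c(OC)cccc12
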